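The route rests on cutting ring A across C1'–C6' and C2'–C3'. Ring A is a 1,4-disubstituted cyclohexane: its C4' methyl and the vicinal C4'–Cl/C5'–Br pair map onto the trisubstituted alkene of an isoprene cycloadduct, and C1' hangs on C7, which can be a ketone carbonyl that activates a vinyl group. One catalyst-controlled Diels–Alder reaction of isoprene with an acyclic vinyl ketone therefore builds ring A, places the methyl para to C1' and sets C1'. The dienophile, (S)-4-silyloxy-7-methylocta-1,6-dien-3-one, already carries C8 and the prenyl chain needed for ring B; it is made in four steps from methyl (S)-glycidate.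

Key step: step 5

Numbering used: ring B (tetrahydropyran) O1, C7 (Me, ring A), C8 (OAc), C9, C10 (Br), C11 (Me2); ring A C1' (on C7), C2', C3', C4' (Me, Cl), C5' (Br), C6'.

Assumption: with boron bound syn to the vinyl group, the (S)-oxazaborolidinium is taken to expose the enone face that gives (R)-C1' (α-C–H···O binding model for acyl dienophiles); this sense is not secured for an acyclic α-silyloxy vinyl ketone, and if it proves opposite the (R)-catalyst from (R)-diphenylprolinol is used with no other change.

Step 1
Reactants: 1 methyl (S)-glycidate; 2 2-methylprop-1-enylmagnesium bromide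
Product: 3 methyl (S)-2-hydroxy-5-methylhex-4-enoate
Conditions: CuBr·SMe2 (10 mol%), THF, −78 → −40 °C; aq. NH4Cl
Reagents that add atoms: none
Why: Copper-catalysed Grignard opening of a glycidic ester occurs by SN2 attack at the unsubstituted C3, so the C2 stereocentre (future C8) is carried over untouched as (S) and the ester survives at low temperature.

Step 2
Reactants: 3 methyl (S)-2-hydroxy-5-methylhex-4-enoate
Product: 4 methyl (S)-2-(tert-butyldimethylsilyloxy)-5-methylhex-4-enoate
Conditions: TBSCl, imidazole, DMF, 23 °C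
Reagents that add atoms: tert-butyldimethylsilyl chloride, CC(C)(C)[Si](C)(C)Cl
Why: Imidazole-promoted silyl ether formation on a secondary α-hydroxy ester installs a bulky, non-chelating, weakly Lewis-basic ether that suits both the boron-catalysed cycloaddition and the later Felkin–Anh addition.

Step 3
Reactants: 4 methyl (S)-2-(tert-butyldimethylsilyloxy)-5-methylhex-4-enoate
Product: 5 (S)-2-(tert-butyldimethylsilyloxy)-N-methoxy-N,5-dimethylhex-4-enamide
Conditions: MeNHOMe·HCl (1.5 equiv), iPrMgCl (3 equiv), THF, −20 → 0 °C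
Reagents that add atoms: N,O-dimethylhydroxylamine hydrochloride, CNOC.Cl
Why: Weinreb amide formation by direct aminolysis of the methyl ester with the chloromagnesium amide is fast below 0 °C, where the α-silyloxy centre does not epimerise.

Step 4
Reactants: 5 (S)-2-(tert-butyldimethylsilyloxy)-N-methoxy-N,5-dimethylhex-4-enamide; 6 vinylmagnesium bromide
Product: 7 (S)-4-(tert-butyldimethylsilyloxy)-7-methylocta-1,6-dien-3-one
Conditions: THF, −78 → 0 °C; inverse quench into cold 1 M HCl; used without delay
Reagents that add atoms: none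
Why: Weinreb ketone synthesis, in which the chelated tetrahedral magnesium adduct holds until work-up so that only one vinyl group is added, and the acidic inverse quench keeps the liberated amine from adding to the enone.

Step 5
Reactants: 7 (S)-4-(tert-butyldimethylsilyloxy)-7-methylocta-1,6-dien-3-one; 8 isoprene
Product: 9 (S)-2-(tert-butyldimethylsilyloxy)-5-methyl-1-[(R)-4-methylcyclohex-3-en-1-yl]hex-4-en-1-one
Conditions: (S)-3,3-diphenyl-1-(o-tolyl)tetrahydro-1H,3H-pyrrolo[1,2-c][1,3,2]oxazaborole (20 mol%), HNTf2 (16 mol%), isoprene (5 equiv), CH2Cl2, −78 → −40 °C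
Reagents that add atoms: none
Why: The ketone oxygen binds the boron of the N-protonated oxazaborolidinium on the lone pair syn to the vinyl group, which lowers the enone LUMO, and isoprene adds in a concerted, asynchronous [4+2] cycloaddition in which the C2'–C3' bond (enone β-carbon to the diene terminus next to the methyl-bearing carbon) is the more advanced. The closest known reaction type is the oxazaborolidinium-catalysed Diels–Alder reaction of acrylates and simple enones with 2-substituted butadienes. Ring A is closed by intermolecular [4+2] annulation, the two σ-bonds C2'–C3' and C1'–C6' forming suprafacially on both components in one step. C1' is the only new stereocentre and is set by the catalyst, whose aryl group on the carbinol carbon covers one face of the bound vinyl group so that the diene adds to the other, while C8 is not touched. The step needs para regioselectivity, secured by the 2-methyl group of isoprene (larger HOMO coefficient at C1) matched to the boron-polarised β-carbon, and catalyst-controlled face selectivity, secured because the C8 substituents lie across the carbonyl from the reacting alkene and the silyl ether oxygen does not compete for boron. The slight excess of oxazaborolidine over HNTf2 leaves no free acid to attack the prenyl alkene or the silyl ether.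

Step 6
Reactants: 9 (S)-2-(tert-butyldimethylsilyloxy)-5-methyl-1-[(R)-4-methylcyclohex-3-en-1-yl]hex-4-en-1-one; 10 methyllithium
Product: 11 (2S,3S)-3-(tert-butyldimethylsilyloxy)-6-methyl-2-[(R)-4-methylcyclohex-3-en-1-yl]hept-5-en-2-ol
Conditions: MeLi, THF, −78 °C; aq. NH4Cl at −78 °C
Reagents that add atoms: none
Why: 1,2-Addition under non-chelating conditions follows the polar Felkin–Anh model (C8–OSi bond anti to the incoming methyl, which passes the C8 hydrogen) and gives the (7S) tertiary alcohol, whereas chelation, which would give the C7 epimer, is disfavoured by the bulky silyl ether and by lithium in THF.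

Step 7
Reactants: 11 (2S,3S)-3-(tert-butyldimethylsilyloxy)-6-methyl-2-[(R)-4-methylcyclohex-3-en-1-yl]hept-5-en-2-ol
Product: 12 tert-butyl{[(2S,3S,5S)-5-bromo-2,6,6-trimethyl-2-[(R)-4-methylcyclohex-3-en-1-yl]oxan-3-yl]oxy}dimethylsilane
Conditions: 2,4,4,6-tetrabromocyclohexa-2,5-dienone (TBCO, 1.1 equiv), CH2Cl2/MeNO2, 0 °C, dark
Reagents that add atoms: 2,4,4,6-tetrabromocyclohexa-2,5-dienone, O=C1C(Br)=CC(Br)(Br)C=C1Br
Why: Bromoetherification in the 6-endo, Markovnikov mode, in which the C7 hydroxyl opens the brominated prenyl alkene at the tertiary C11 by anti addition through a chair-like transition state with ring A equatorial and the C8 silyloxy group axial, so that bromine ends equatorial at C10 (10S), while the ring A alkene has no comparably placed nucleophile and is brominated only reversibly.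

Step 8
Reactants: 12 tert-butyl{[(2S,3S,5S)-5-bromo-2,6,6-trimethyl-2-[(R)-4-methylcyclohex-3-en-1-yl]oxan-3-yl]oxy}dimethylsilane
Product: 13 (2S,3S,5S)-5-bromo-2,6,6-trimethyl-2-[(R)-4-methylcyclohex-3-en-1-yl]oxan-3-ol
Conditions: HF·pyridine, pyridine, THF, 0 → 23 °C
Reagents that add atoms: none
Why: Fluoride-mediated desilylation under buffered, non-basic conditions forms no alkoxide next to the C10 bromide and leaves the ring A alkene untouched.

Step 9
Reactants: 13 (2S,3S,5S)-5-bromo-2,6,6-trimethyl-2-[(R)-4-methylcyclohex-3-en-1-yl]oxan-3-ol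
Product: 14 (2S,3S,5S)-5-bromo-2,6,6-trimethyl-2-[(R)-4-methylcyclohex-3-en-1-yl]oxan-3-yl acetate
Conditions: Ac2O, 4-(dimethylamino)pyridine (10 mol%), pyridine, 23 °C
Reagents that add atoms: acetic anhydride, CC(=O)OC(C)=O
Why: Acylation by nucleophilic catalysis esterifies the axial secondary C8 alcohol, the only hydroxyl group present.

Step 10
Reactants: 14 (2S,3S,5S)-5-bromo-2,6,6-trimethyl-2-[(R)-4-methylcyclohex-3-en-1-yl]oxan-3-yl acetate
Product: 15 (2S,3S,5S)-5-bromo-2,6,6-trimethyl-2-[(1R,4R,6S)-1-methyl-7-oxabicyclo[4.1.0]heptan-4-yl]oxan-3-yl acetate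
Conditions: 1,2:4,5-di-O-isopropylidene-β-L-erythro-2,3-hexodiulo-2,6-pyranose (30 mol%), Oxone, K2CO3, Bu4NHSO4, MeCN/dimethoxymethane/aq. Na2B4O7–Na2EDTA buffer (pH 10.5), 0 °C
Reagents that add atoms: potassium peroxymonosulfate (active component of Oxone), [K+].[O-]S(=O)(=O)OO
Why: Shi epoxidation of the only alkene, in which the remote C1' centre gives no useful substrate bias and the L-fructose-derived ketone is the antipode whose spiro transition state delivers oxygen to the ring A face trans to the C1'–C7 bond (4'R,5'S), the acetate surviving the cold buffered medium.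

Step 11
Reactants: 15 (2S,3S,5S)-5-bromo-2,6,6-trimethyl-2-[(1R,4R,6S)-1-methyl-7-oxabicyclo[4.1.0]heptan-4-yl]oxan-3-yl acetate
Product: 16 (2S,3S,5S)-5-bromo-2-[(1R,3S,4S)-4-bromo-3-hydroxy-4-methylcyclohexyl]-2,6,6-trimethyloxan-3-yl acetate
Conditions: 48% aq. HBr, CHCl3, 0 °C, short contact; crude product used directly
Reagents that add atoms: hydrogen bromide, Br
Why: Acid-mediated epoxide opening by bromide at the tertiary C4' with inversion is at once the Markovnikov and the trans-diaxial (Fürst–Plattner) mode for this epoxide, and gives bromine axial at C4' (cis to C7) and the C5' hydroxyl axial (trans to C7).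

Step 12
Reactants: 16 (2S,3S,5S)-5-bromo-2-[(1R,3S,4S)-4-bromo-3-hydroxy-4-methylcyclohexyl]-2,6,6-trimethyloxan-3-yl acetate
Product: 19 acetylcaespitol, via chlorosulfite 17 (not isolated), via bromonium chloride 18 (not isolated)
Conditions: SOCl2 (1.5 equiv), pyridine (2 equiv), CH2Cl2, −20 → 0 °C; no heating
Reagents that add atoms: thionyl chloride, O=S(Cl)Cl
Why: Deoxychlorination with neighbouring-bromine participation, in which the chlorosulfite of the axial C5' alcohol ionises with backside assistance of the anti-periplanar C4' bromine to a bromonium ion on the face cis to C7 and chloride opens it at the tertiary C4' (Markovnikov) from the opposite face, so that bromine ends at C5' (5'R) and chlorine at C4' (4'R), trans and both equatorial.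

Compound list

1 | methyl (S)-glycidate [methyl (2S)-oxirane-2-carboxylate] | COC(=O)[C@@H]1CO1 | starting material
2 | 2-methylprop-1-enylmagnesium bromide | CC(C)=C[Mg]Br | starting material
3 | methyl (S)-2-hydroxy-5-methylhex-4-enoate | CC(C)=CC[C@H](O)C(=O)OC | intermediate
4 | methyl (S)-2-(tert-butyldimethylsilyloxy)-5-methylhex-4-enoate | CC(C)=CC[C@H](O[Si](C)(C)C(C)(C)C)C(=O)OC | intermediate
5 | (S)-2-(tert-butyldimethylsilyloxy)-N-methoxy-N,5-dimethylhex-4-enamide | CC(C)=CC[C@H](O[Si](C)(C)C(C)(C)C)C(=O)N(C)OC | intermediate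
6 | vinylmagnesium bromide | C=C[Mg]Br | starting material
7 | (S)-4-(tert-butyldimethylsilyloxy)-7-methylocta-1,6-dien-3-one | CC(C)=CC[C@H](O[Si](C)(C)C(C)(C)C)C(=O)C=C | intermediate
8 | isoprene | C=CC(C)=C | starting material
9 | (S)-2-(tert-butyldimethylsilyloxy)-5-methyl-1-[(R)-4-methylcyclohex-3-en-1-yl]hex-4-en-1-one | CC(C)=CC[C@H](O[Si](C)(C)C(C)(C)C)C(=O)[C@@H]1CCC(C)=CC1 | intermediate
10 | methyllithium | [Li]C | starting material
11 | (2S,3S)-3-(tert-butyldimethylsilyloxy)-6-methyl-2-[(R)-4-methylcyclohex-3-en-1-yl]hept-5-en-2-ol | CC(C)=CC[C@H](O[Si](C)(C)C(C)(C)C)[C@@](C)(O)[C@@H]1CCC(C)=CC1 | intermediate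
12 | tert-butyl{[(2S,3S,5S)-5-bromo-2,6,6-trimethyl-2-[(R)-4-methylcyclohex-3-en-1-yl]oxan-3-yl]oxy}dimethylsilane | CC(C)(C)[Si](C)(C)O[C@H]1C[C@H](Br)C(C)(C)O[C@@]1(C)[C@@H]1CCC(C)=CC1 | intermediate
13 | (2S,3S,5S)-5-bromo-2,6,6-trimethyl-2-[(R)-4-methylcyclohex-3-en-1-yl]oxan-3-ol | O[C@H]1C[C@H](Br)C(C)(C)O[C@@]1(C)[C@@H]1CCC(C)=CC1 | intermediate
14 | (2S,3S,5S)-5-bromo-2,6,6-trimethyl-2-[(R)-4-methylcyclohex-3-en-1-yl]oxan-3-yl acetate | CC(=O)O[C@H]1C[C@H](Br)C(C)(C)O[C@@]1(C)[C@@H]1CCC(C)=CC1 | intermediate
15 | (2S,3S,5S)-5-bromo-2,6,6-trimethyl-2-[(1R,4R,6S)-1-methyl-7-oxabicyclo[4.1.0]heptan-4-yl]oxan-3-yl acetate (epoxide oxygen trans to the C1'–C7 bond) | CC(=O)O[C@H]1C[C@H](Br)C(C)(C)O[C@@]1(C)[C@@H]1CC[C@@]2(C)O[C@H]2C1 | intermediate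
16 | (2S,3S,5S)-5-bromo-2-[(1R,3S,4S)-4-bromo-3-hydroxy-4-methylcyclohexyl]-2,6,6-trimethyloxan-3-yl acetate | CC(=O)O[C@H]1C[C@H](Br)C(C)(C)O[C@@]1(C)[C@@H]1CC[C@](C)(Br)[C@@H](O)C1 | intermediate
17 | chlorosulfite of 16 at the C5' oxygen | CC(=O)O[C@H]1C[C@H](Br)C(C)(C)O[C@@]1(C)[C@@H]1CC[C@](C)(Br)[C@@H](OS(Cl)=O)C1 | intermediate
18 | C4',C5'-bromonium chloride, bromine bridging on the ring A face cis to C7 | CC(=O)O[C@H]1C[C@H](Br)C(C)(C)O[C@@]1(C)[C@@H]1CC[C@]2(C)[Br+][C@@H]2C1.[Cl-] | intermediate
19 | acetylcaespitol, (2S,3S,5S)-5-bromo-2-[(1R,3R,4R)-3-bromo-4-chloro-4-methylcyclohexyl]-2,6,6-trimethyloxan-3-yl acetate | CC(=O)O[C@H]1C[C@H](Br)C(C)(C)O[C@@]1(C)[C@@H]1CC[C@@](C)(Cl)[C@H](Br)C1 | target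

Total step count: 12. Longest linear sequence: 12 steps, from methyl (S)-glycidate 1.

Steps most likely to fail

1. Step 5 (key step). Face selection may be governed in part by the resident C8 centre instead of the catalyst, or the prenyl alkene may add to the boron-activated enone in an ene-type cyclisation before isoprene does. The fallback replaces one-point boron activation by two-point binding of a free hydroxy enone to a chiral copper complex. It sets out from 3: aminolysis with MeNHOMe·HCl and iPrMgCl gives (S)-2-hydroxy-N-methoxy-N,5-dimethylhex-4-enamide F1, and excess 6 converts it into (S)-4-hydroxy-7-methylocta-1,6-dien-3-one F2. F2 chelates divalent copper through its hydroxyl and carbonyl oxygens and reacts with 8 under Cu(OTf)2 and 2,2'-(propane-2,2-diyl)bis(4-tert-butyl-4,5-dihydrooxazole), the ligand antipode being chosen for the (R)-C1' sense, to give (S)-2-hydroxy-5-methyl-1-[(R)-4-methylcyclohex-3-en-1-yl]hex-4-en-1-one F3. Silylation with TBSOTf and 2,6-lutidine comes back to the route at 9.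

2. Step 7. Closure may take the 5-exo course at C10 to a tetrahydrofuran, a boat-like closure may give the C10 epimer, or electrophilic bromine may be consumed at the ring A alkene. The fallback separates ring closure from bromine introduction. From 11, Hg(OCOCF3)2 in MeNO2 at 0 °C followed by aqueous KBr closes the tetrahydropyran by oxymercuration at the tertiary C11, a reversible process with a strong 6-endo preference. This gives bromo{(3S,5S,6S)-5-(tert-butyldimethylsilyloxy)-2,2,6-trimethyl-6-[(R)-4-methylcyclohex-3-en-1-yl]oxan-3-yl}mercury F4. Brominative demercuration with Br2 and LiBr in pyridine replaces divalent mercury by bromine with retention at C10 and comes back at 12.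

3. Step 12. Chloride may capture the bridged ion at the secondary C5' (diaxial opening without bromine shift), the tertiary bromide may lose HBr, or bromine may be handed back to chloride so that face control is lost. The fallback splits the bromine shift from the chloride introduction and uses weakly nucleophilic, ionising conditions, which favour capture at the tertiary carbon. From 16, Tf2O and 2,6-lutidine in CH2Cl2 at −78 °C give (2S,3S,5S)-5-bromo-2-[(1R,3S,4S)-4-bromo-4-methyl-3-(trifluoromethylsulfonyloxy)cyclohexyl]-2,6,6-trimethyloxan-3-yl acetate F5. Warming F5 in wet THF with NaHCO3 ionises it with bromine assistance, and water adds at C4' to give (2S,3S,5S)-5-bromo-2-[(1R,3R,4R)-3-bromo-4-hydroxy-4-methylcyclohexyl]-2,6,6-trimethyloxan-3-yl acetate F6. Anhydrous HCl in CH2Cl2 at −20 °C then exchanges the tertiary hydroxyl for chloride with retention, through the same bromine-bridged cation, and comes back at 19.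

Further compounds

F1 | step 5 | (S)-2-hydroxy-N-methoxy-N,5-dimethylhex-4-enamide | CC(C)=CC[C@H](O)C(=O)N(C)OC
F2 | step 5 | (S)-4-hydroxy-7-methylocta-1,6-dien-3-one | CC(C)=CC[C@H](O)C(=O)C=C
F3 | step 5 | (S)-2-hydroxy-5-methyl-1-[(R)-4-methylcyclohex-3-en-1-yl]hex-4-en-1-one | CC(C)=CC[C@H](O)C(=O)[C@@H]1CCC(C)=CC1
F4 | step 7 | bromo{(3S,5S,6S)-5-(tert-butyldimethylsilyloxy)-2,2,6-trimethyl-6-[(R)-4-methylcyclohex-3-en-1-yl]oxan-3-yl}mercury | CC(C)(C)[Si](C)(C)O[C@H]1C[C@H]([Hg]Br)C(C)(C)O[C@@]1(C)[C@@H]1CCC(C)=CC1
F5 | step 12 | (2S,3S,5S)-5-bromo-2-[(1R,3S,4S)-4-bromo-4-methyl-3-(trifluoromethylsulfonyloxy)cyclohexyl]-2,6,6-trimethyloxan-3-yl acetate | CC(=O)O[C@H]1C[C@H](Br)C(C)(C)O[C@@]1(C)[C@@H]1CC[C@](C)(Br)[C@@H](OS(=O)(=O)C(F)(F)F)C1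
F6 | step 12 | (2S,3S,5S)-5-bromo-2-[(1R,3R,4R)-3-bromo-4-hydroxy-4-methylcyclohexyl]-2,6,6-trimethyloxan-3-yl acetate | CC(=O)O[C@H]1C[C@H](Br)C(C)(C)O[C@@]1(C)[C@@H]1CC[C@@](C)(O)[C@H](Br)C1
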